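**Retrosynthetic overview**

1. Target 27 comes from the macrocyclic (4Z)-olefin 26 by epoxidation directed by the 2-OH group. The cis-4,5-oxirane has its oxygen on the same ring face as the C2 hydroxyl, so it is the oxidation product of a Z-C4=C5 double bond in the ten-membered ring B.
2. 26 comes from seco-diene 25 by ring-closing metathesis at C4=C5. The enabling feature: C4 (quaternary oxirane carbon carrying C15) and C5 (oxirane CH next to the lactone carbinol C6) are the only electron-rich terminal olefin carbons of 25, and the trans-fused α-methylene-γ-lactone (ring A: O–C12–C11–C7–C6) together with the trans-1,10-oxirane folds the chain between them.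
3. 25 comes from lactone aldehyde 9: C8–C9 by vinylogous Mukaiyama aldol with dienol ether 11, C2–C3 by Keck methallylation with 14, the 1,10-oxirane by 2-OH-directed epoxidation, the exo-methylene by Mannich/elimination, the angelate by mixed-anhydride esterification.
4. 9 comes from an Evans syn-aldol of succinate imide 3 with acrolein 4 followed by lactonisation, which sets C6 and C7.
5. Ring order: ring A (lactone, step 2), 1,10-oxirane (step 9), ring B (carbocycle, step 15), 4,5-oxirane (step 16).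

Key step: step 15

Assumption (remark on the chemistry): germacrane numbering is used throughout (ring carbons C1–C10, lactone carbons C11–C13, C14 on C10, C15 on C4). The (S)-BINOL–titanium catalyst and the D-tryptophan-derived boron promoter are assumed to expose the Si face of their aldehydes, as in their accepted transition-state models.

**Route**

Step 1
Reactants: 1 (S)-4-benzyl-1,3-oxazolidin-2-one; 2 methyl 4-chloro-4-oxobutanoate
Product: 3 methyl 4-[(4S)-4-benzyl-2-oxo-1,3-oxazolidin-3-yl]-4-oxobutanoate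
Conditions: n-BuLi, THF, −78 °C; then 2, −78 to 0 °C
Reagents that add atoms: none
Why: N-acylation of the lithiated oxazolidinone by the acid chloride (imide formation) is much faster than attack on the methyl ester.

Step 2
Reactants: 3 methyl 4-[(4S)-4-benzyl-2-oxo-1,3-oxazolidin-3-yl]-4-oxobutanoate; 4 acrolein
Product: 6 (4S)-4-benzyl-3-{[(2R,3S)-5-oxo-2-vinyltetrahydrofuran-3-yl]carbonyl}-1,3-oxazolidin-2-one, via aldol adduct 5 (not isolated)
Conditions: Bu2BOTf, iPr2NEt, CH2Cl2, −78 to 0 °C; 4, −78 °C; H2O2, MeOH, pH 7 buffer, 0 °C; crude, PPTS (cat.), PhMe, 60 °C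
Reagents that add atoms: none
Why: Evans syn-aldol reaction: the (Z)-dibutylboron enolate adds to acrolein through a Zimmerman–Traxler chair in which the benzyl group of the auxiliary blocks one enolate face, setting C7 (S) and C6 (R) syn, and the γ-hydroxy ester then closes under mild acid to the trans-4,5-disubstituted γ-lactone (ring A).

Step 3
Reactants: 6 (4S)-4-benzyl-3-{[(2R,3S)-5-oxo-2-vinyltetrahydrofuran-3-yl]carbonyl}-1,3-oxazolidin-2-one
Product: 7 (2R,3S)-5-oxo-2-vinyltetrahydrofuran-3-carboxylic acid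
Conditions: LiOH, H2O2, THF/H2O, 0 °C; Na2SO3; HCl to pH 2
Reagents that add atoms: hydrogen peroxide OO
Why: Lithium hydroperoxide hydrolysis of the N-acyl oxazolidinone: the hydroperoxide anion attacks the exocyclic imide carbonyl selectively, auxiliary 1 is recovered, and any lactone that opens recloses on acidification without touching C6 or C7.

Step 4
Reactants: 7 (2R,3S)-5-oxo-2-vinyltetrahydrofuran-3-carboxylic acid
Product: 9 (2R,3S)-5-oxo-2-vinyltetrahydrofuran-3-carbaldehyde, via acid chloride 8 (not isolated)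
Conditions: (COCl)2, DMF (cat.), CH2Cl2, 0 °C to rt; evaporate; LiAlH(OtBu)3, THF, −78 °C
Reagents that add atoms: none
Why: Acid chloride formation (Vilsmeier catalysis) followed by low-temperature reduction with the hindered hydride LiAlH(OtBu)3 stops at the aldehyde and leaves lactone and vinyl group alone; the β-acyloxy aldehyde is used crude to avoid C7 epimerisation or β-elimination.

Step 5
Reactants: 10 3-methylbut-2-enal
Product: 11 tert-butyl(dimethyl){[(1E)-3-methylbuta-1,3-dien-1-yl]oxy}silane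
Conditions: TBSOTf, Et3N, Et2O, 0 °C to rt
Reagents that add atoms: tert-butyldimethylsilyl triflate CC(C)(C)[Si](C)(C)OS(=O)(=O)C(F)(F)F
Why: Silyl triflate/amine soft enolisation removes a γ-hydrogen of the enal and gives the (1E)-silyl dienol ether, the nucleophile for the vinylogous aldol reaction.

Step 6
Reactants: 9 (2R,3S)-5-oxo-2-vinyltetrahydrofuran-3-carbaldehyde; 11 tert-butyl(dimethyl){[(1E)-3-methylbuta-1,3-dien-1-yl]oxy}silane
Product: 12 (2E,5S)-5-hydroxy-3-methyl-5-[(2R,3R)-5-oxo-2-vinyltetrahydrofuran-3-yl]pent-2-enal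
Conditions: N-tosyl-D-tryptophan, PhBCl2, CH2Cl2 (forms the B-phenyl N-tosyl oxazaborolidinone, 1.2 equiv); then 9, 11, iPrOH, EtCN, −78 °C
Reagents that add atoms: none
Why: Vinylogous Mukaiyama aldol reaction: the chiral boron Lewis acid activates the aldehyde and exposes its Si face, the dienol ether attacks through its terminal CH2 (C9) in an open transition state to set C8 (S) under reagent control, and the conjugated (2E)-enal carrying the C14 methyl is restored.

Step 7
Reactants: 12 (2E,5S)-5-hydroxy-3-methyl-5-[(2R,3R)-5-oxo-2-vinyltetrahydrofuran-3-yl]pent-2-enal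
Product: 13 (2E,5S)-3-methyl-5-[(2R,3S)-5-oxo-2-vinyltetrahydrofuran-3-yl]-5-(triethylsilyloxy)pent-2-enal
Conditions: Et3SiCl, imidazole, CH2Cl2, 0 °C
Reagents that add atoms: chlorotriethylsilane CC[Si](Cl)(CC)CC
Why: Silylation of the secondary C8 alcohol under weakly basic conditions (no enolisation of the enal, no translactonisation) masks it for the allylation and enolate steps.

Step 8
Reactants: 13 (2E,5S)-3-methyl-5-[(2R,3S)-5-oxo-2-vinyltetrahydrofuran-3-yl]-5-(triethylsilyloxy)pent-2-enal; 14 tributyl(2-methylprop-2-en-1-yl)stannane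
Product: 15 (4S,5R)-4-[(1S,3E,5S)-5-hydroxy-3,7-dimethyl-1-(triethylsilyloxy)octa-3,7-dien-1-yl]-5-vinyldihydrofuran-2(3H)-one
Conditions: (S)-BINOL (20 mol %), Ti(OiPr)4 (10 mol %), 4 Å MS, CH2Cl2, −20 °C; aq. NaHCO3
Reagents that add atoms: none
Why: Keck asymmetric allylation: the (S)-BINOL–titanium Lewis acid directs the methallylstannane to the Si face of the enal carbonyl in an open transition state (1,2-addition), setting C2 (S) under catalyst control because the existing stereocentres are remote.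

Step 9
Reactants: 15 (4S,5R)-4-[(1S,3E,5S)-5-hydroxy-3,7-dimethyl-1-(triethylsilyloxy)octa-3,7-dien-1-yl]-5-vinyldihydrofuran-2(3H)-one
Product: 16 (4S,5R)-4-[(1S)-2-{(2R,3R)-3-[(1S)-1-hydroxy-3-methylbut-3-en-1-yl]-2-methyloxiran-2-yl}-1-(triethylsilyloxy)ethyl]-5-vinyldihydrofuran-2(3H)-one
Conditions: mCPBA (1.05 equiv), NaHCO3, CH2Cl2, −20 to 0 °C
Reagents that add atoms: 3-chloroperoxybenzoic acid O=C(OO)c1cccc(Cl)c1
Why: Hydroxyl-directed (Henbest-type) peracid epoxidation: A(1,3) strain between the C14 methyl (cis to C2) and the carbinol substituents holds the C2–H bond in the olefin plane, so the hydrogen-bonded peracid delivers oxygen to the face bearing the hydroxyl and gives the threo (1R,10R) trans-oxirane, the trisubstituted allylic olefin reacting ahead of the 1,1-disubstituted and monosubstituted ones.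

Step 10
Reactants: 16 (4S,5R)-4-[(1S)-2-{(2R,3R)-3-[(1S)-1-hydroxy-3-methylbut-3-en-1-yl]-2-methyloxiran-2-yl}-1-(triethylsilyloxy)ethyl]-5-vinyldihydrofuran-2(3H)-one
Product: 17 (4S,5R)-4-[(1S)-2-{(2R,3R)-3-[(1S)-1-(tert-butyldimethylsilyloxy)-3-methylbut-3-en-1-yl]-2-methyloxiran-2-yl}-1-(triethylsilyloxy)ethyl]-5-vinyldihydrofuran-2(3H)-one
Conditions: TBSOTf, 2,6-lutidine, CH2Cl2, −78 °C
Reagents that add atoms: tert-butyldimethylsilyl triflate CC(C)(C)[Si](C)(C)OS(=O)(=O)C(F)(F)F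
Why: Low-temperature silylation with the silyl triflate and a hindered base protects the C2 alcohol without Payne rearrangement or opening of the neighbouring oxirane.

Step 11
Reactants: 17 (4S,5R)-4-[(1S)-2-{(2R,3R)-3-[(1S)-1-(tert-butyldimethylsilyloxy)-3-methylbut-3-en-1-yl]-2-methyloxiran-2-yl}-1-(triethylsilyloxy)ethyl]-5-vinyldihydrofuran-2(3H)-one
Product: 20 (4S,5R)-4-[(1S)-2-{(2R,3R)-3-[(1S)-1-(tert-butyldimethylsilyloxy)-3-methylbut-3-en-1-yl]-2-methyloxiran-2-yl}-1-(triethylsilyloxy)ethyl]-3-methylidene-5-vinyldihydrofuran-2(3H)-one, via Mannich base 18 (not isolated), via ammonium iodide 19 (not isolated)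
Conditions: LiN(iPr)2, THF, −78 °C; Me2N=CH2 iodide (Eschenmoser's salt), −78 °C to rt; MeI, MeOH, rt; aq. NaHCO3, CH2Cl2
Reagents that add atoms: dimethyl(methylidene)ammonium iodide C=[N+](C)C.[I-]
Why: α-Methylenation of the lactone by enolate Mannich reaction with Eschenmoser's salt, N-quaternisation and E1cB-type loss of trimethylamine; only C11 is deprotonated, so C6 and C7 are untouched and the transient C11 stereocentre is destroyed.

Step 12
Reactants: 20 (4S,5R)-4-[(1S)-2-{(2R,3R)-3-[(1S)-1-(tert-butyldimethylsilyloxy)-3-methylbut-3-en-1-yl]-2-methyloxiran-2-yl}-1-(triethylsilyloxy)ethyl]-3-methylidene-5-vinyldihydrofuran-2(3H)-one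
Product: 21 (4R,5R)-4-[(1S)-2-{(2R,3R)-3-[(1S)-1-(tert-butyldimethylsilyloxy)-3-methylbut-3-en-1-yl]-2-methyloxiran-2-yl}-1-hydroxyethyl]-3-methylidene-5-vinyldihydrofuran-2(3H)-one
Conditions: HF·pyridine, pyridine, THF, 0 °C
Reagents that add atoms: none
Why: Chemoselective desilylation: the triethylsilyl ether is cleaved by buffered HF·pyridine much faster than the tert-butyldimethylsilyl ether, freeing only the C8 alcohol under conditions too mild for translactonisation or oxirane opening.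

Step 13
Reactants: 21 (4R,5R)-4-[(1S)-2-{(2R,3R)-3-[(1S)-1-(tert-butyldimethylsilyloxy)-3-methylbut-3-en-1-yl]-2-methyloxiran-2-yl}-1-hydroxyethyl]-3-methylidene-5-vinyldihydrofuran-2(3H)-one; 22 angelic acid, (2Z)-2-methylbut-2-enoic acid
Product: 24 (1S)-2-{(2R,3R)-3-[(1S)-1-(tert-butyldimethylsilyloxy)-3-methylbut-3-en-1-yl]-2-methyloxiran-2-yl}-1-[(2R,3R)-4-methylidene-5-oxo-2-vinyltetrahydrofuran-3-yl]ethyl (2Z)-2-methylbut-2-enoate, via mixed anhydride 23 (not isolated)
Conditions: 22, 2,4,6-trichlorobenzoyl chloride, Et3N, PhMe, rt; then 21, 75 °C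
Reagents that add atoms: none
Why: Yamaguchi-type esterification through the 2,4,6-trichlorobenzoyl mixed anhydride without a nucleophilic catalyst acylates the hindered C8 alcohol with retention at C8 and keeps the Z (angelate) geometry, which pyridine-type acyl-transfer catalysts tend to isomerise.

Step 14
Reactants: 24 (1S)-2-{(2R,3R)-3-[(1S)-1-(tert-butyldimethylsilyloxy)-3-methylbut-3-en-1-yl]-2-methyloxiran-2-yl}-1-[(2R,3R)-4-methylidene-5-oxo-2-vinyltetrahydrofuran-3-yl]ethyl (2Z)-2-methylbut-2-enoate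
Product: 25 (1S)-2-{(2R,3R)-3-[(1S)-1-hydroxy-3-methylbut-3-en-1-yl]-2-methyloxiran-2-yl}-1-[(2R,3R)-4-methylidene-5-oxo-2-vinyltetrahydrofuran-3-yl]ethyl (2Z)-2-methylbut-2-enoate
Conditions: Bu4NF, AcOH, THF, 0 °C to rt
Reagents that add atoms: none
Why: Fluoride-mediated cleavage of the silyl ether, buffered with acetic acid so that the α-methylene lactone, the angelate and the oxirane survive, unveils the C2 alcohol needed as directing group.

Step 15
Reactants: 25 (1S)-2-{(2R,3R)-3-[(1S)-1-hydroxy-3-methylbut-3-en-1-yl]-2-methyloxiran-2-yl}-1-[(2R,3R)-4-methylidene-5-oxo-2-vinyltetrahydrofuran-3-yl]ethyl (2Z)-2-methylbut-2-enoate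
Product: 26 (1R,2S,4Z,6R,7R,8S,10R)-8-angeloyloxy-1,10-epoxy-2-hydroxygermacra-4,11(13)-dien-12,6-olide
Conditions: second-generation Hoveyda–Grubbs catalyst RuCl2(H2IMes)(=CH-C6H4-2-OiPr) (15 mol %, two portions), 1,4-benzoquinone (30 mol %), PhMe (0.5 mM), 80 °C, argon sparge
Reagents that add atoms: none
Why: Ring-closing olefin metathesis by the Chauvin mechanism: the ruthenium alkylidene loads onto the unhindered C5 vinyl group, the C5 carbene undergoes [2+2] cycloaddition with the 1,1-disubstituted C4 olefin, and cycloreversion releases ethene, so the C4–C5 bond is formed as a double bond. The closest known reaction type is RCM closure of the trisubstituted C4=C5 olefin in medium-ring sesquiterpene lactones and in other functionalised nine- and ten-membered carbocycles. One ring is closed, ring B, as a ten-membered carbocycle by macrocyclising metathesis of an α,ω-diene whose termini are brought together by two turn elements, the trans-fused lactone (ring A) at C6–C7 and the trans-1,10-oxirane. No stereocentre is created; the new stereo-element, the 4Z geometry, should be set by ring strain, the cis-fused metallacyclobutane being the less strained path to a ten-membered ring. The step needs chemoselectivity among five C=C bonds and cyclisation over oligomerisation: the angelate and α-methylene lactone olefins are electron-poor, hindered spectators, the C1=C10 olefin that would otherwise close a cyclohexene is already masked as the oxirane, and high dilution, ethene removal and benzoquinone (against ruthenium hydride isomerisation) favour the ring.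

Step 16
Reactants: 26 (1R,2S,4Z,6R,7R,8S,10R)-8-angeloyloxy-1,10-epoxy-2-hydroxygermacra-4,11(13)-dien-12,6-olide
Product: 27 (1R,2S,4R,5S,6S,7R,8S,10R)-8-angeloyloxy-1,10:4,5-diepoxy-2-hydroxygermacr-11(13)-en-12,6-olide (target)
Conditions: VO(acac)2 (5 mol %), tBuOOH (1.5 equiv, in decane), CH2Cl2, 0 °C to rt
Reagents that add atoms: tert-butyl hydroperoxide CC(C)(C)OO
Why: Vanadium-catalysed hydroxyl-directed epoxidation: the vanadate ester of the homoallylic C2 alcohol delivers the peroxide oxygen intramolecularly to the face of the Z-C4=C5 olefin on which the hydroxyl sits, giving the cis-oxirane with C4 (R) and C5 (S), while the electron-poor angelate and α-methylene lactone olefins do not react with this electrophilic oxidant.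

**Compound list**

1 | (S)-4-benzyl-1,3-oxazolidin-2-one | O=C1N[C@@H](Cc2ccccc2)CO1 | starting material
2 | methyl 4-chloro-4-oxobutanoate | COC(=O)CCC(Cl)=O | starting material
3 | methyl 4-[(4S)-4-benzyl-2-oxo-1,3-oxazolidin-3-yl]-4-oxobutanoate | COC(=O)CCC(=O)N1[C@@H](Cc2ccccc2)COC1=O | intermediate
4 | acrolein (prop-2-enal) | C=CC=O | starting material
5 | methyl (3S,4R)-3-{[(4S)-4-benzyl-2-oxo-1,3-oxazolidin-3-yl]carbonyl}-4-hydroxyhex-5-enoate (aldol adduct) | COC(=O)C[C@@H]([C@H](O)C=C)C(=O)N1[C@@H](Cc2ccccc2)COC1=O | intermediate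
6 | (4S)-4-benzyl-3-{[(2R,3S)-5-oxo-2-vinyltetrahydrofuran-3-yl]carbonyl}-1,3-oxazolidin-2-one | C=C[C@H]1OC(=O)C[C@@H]1C(=O)N1[C@@H](Cc2ccccc2)COC1=O | intermediate
7 | (2R,3S)-5-oxo-2-vinyltetrahydrofuran-3-carboxylic acid | C=C[C@H]1OC(=O)C[C@@H]1C(=O)O | intermediate
8 | (2R,3S)-5-oxo-2-vinyltetrahydrofuran-3-carbonyl chloride | C=C[C@H]1OC(=O)C[C@@H]1C(Cl)=O | intermediate
9 | (2R,3S)-5-oxo-2-vinyltetrahydrofuran-3-carbaldehyde | C=C[C@H]1OC(=O)C[C@@H]1C=O | intermediate
10 | 3-methylbut-2-enal | CC(C)=CC=O | starting material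
11 | tert-butyl(dimethyl){[(1E)-3-methylbuta-1,3-dien-1-yl]oxy}silane | C=C(C)/C=C/O[Si](C)(C)C(C)(C)C | intermediate
12 | (2E,5S)-5-hydroxy-3-methyl-5-[(2R,3R)-5-oxo-2-vinyltetrahydrofuran-3-yl]pent-2-enal | C=C[C@H]1OC(=O)C[C@@H]1[C@@H](O)C/C(C)=C/C=O | intermediate
13 | (2E,5S)-3-methyl-5-[(2R,3S)-5-oxo-2-vinyltetrahydrofuran-3-yl]-5-(triethylsilyloxy)pent-2-enal | C=C[C@H]1OC(=O)C[C@@H]1[C@@H](O[Si](CC)(CC)CC)C/C(C)=C/C=O | intermediate
14 | tributyl(2-methylprop-2-en-1-yl)stannane | CC(=C)C[Sn](CCCC)(CCCC)CCCC | starting material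
15 | (4S,5R)-4-[(1S,3E,5S)-5-hydroxy-3,7-dimethyl-1-(triethylsilyloxy)octa-3,7-dien-1-yl]-5-vinyldihydrofuran-2(3H)-one | C=C[C@H]1OC(=O)C[C@@H]1[C@@H](O[Si](CC)(CC)CC)C/C(C)=C/[C@@H](O)CC(C)=C | intermediate
16 | (4S,5R)-4-[(1S)-2-{(2R,3R)-3-[(1S)-1-hydroxy-3-methylbut-3-en-1-yl]-2-methyloxiran-2-yl}-1-(triethylsilyloxy)ethyl]-5-vinyldihydrofuran-2(3H)-one | C=C[C@H]1OC(=O)C[C@@H]1[C@@H](O[Si](CC)(CC)CC)C[C@@]1(C)O[C@@H]1[C@@H](O)CC(C)=C | intermediate
17 | (4S,5R)-4-[(1S)-2-{(2R,3R)-3-[(1S)-1-(tert-butyldimethylsilyloxy)-3-methylbut-3-en-1-yl]-2-methyloxiran-2-yl}-1-(triethylsilyloxy)ethyl]-5-vinyldihydrofuran-2(3H)-one | C=C[C@H]1OC(=O)C[C@@H]1[C@@H](O[Si](CC)(CC)CC)C[C@@]1(C)O[C@@H]1[C@@H](O[Si](C)(C)C(C)(C)C)CC(C)=C | intermediate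
18 | Mannich base: 17 carrying a (dimethylamino)methyl group on C11 (lactone C3), C11 epimers | C=C[C@H]1OC(=O)C(CN(C)C)[C@@H]1[C@@H](O[Si](CC)(CC)CC)C[C@@]1(C)O[C@@H]1[C@@H](O[Si](C)(C)C(C)(C)C)CC(C)=C | intermediate
19 | ammonium iodide: 17 carrying a (trimethylammonio)methyl group on C11, iodide salt, C11 epimers | C=C[C@H]1OC(=O)C(C[N+](C)(C)C)[C@@H]1[C@@H](O[Si](CC)(CC)CC)C[C@@]1(C)O[C@@H]1[C@@H](O[Si](C)(C)C(C)(C)C)CC(C)=C.[I-] | intermediate
20 | (4S,5R)-4-[(1S)-2-{(2R,3R)-3-[(1S)-1-(tert-butyldimethylsilyloxy)-3-methylbut-3-en-1-yl]-2-methyloxiran-2-yl}-1-(triethylsilyloxy)ethyl]-3-methylidene-5-vinyldihydrofuran-2(3H)-one | C=C[C@H]1OC(=O)C(=C)[C@@H]1[C@@H](O[Si](CC)(CC)CC)C[C@@]1(C)O[C@@H]1[C@@H](O[Si](C)(C)C(C)(C)C)CC(C)=C | intermediate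
21 | (4R,5R)-4-[(1S)-2-{(2R,3R)-3-[(1S)-1-(tert-butyldimethylsilyloxy)-3-methylbut-3-en-1-yl]-2-methyloxiran-2-yl}-1-hydroxyethyl]-3-methylidene-5-vinyldihydrofuran-2(3H)-one | C=C[C@H]1OC(=O)C(=C)[C@@H]1[C@@H](O)C[C@@]1(C)O[C@@H]1[C@@H](O[Si](C)(C)C(C)(C)C)CC(C)=C | intermediate
22 | angelic acid, (2Z)-2-methylbut-2-enoic acid | C/C=C(/C)C(=O)O | starting material
23 | (2Z)-2-methylbut-2-enoic 2,4,6-trichlorobenzoic anhydride (mixed anhydride) | C/C=C(/C)C(=O)OC(=O)c1c(Cl)cc(Cl)cc1Cl | intermediate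
24 | (1S)-2-{(2R,3R)-3-[(1S)-1-(tert-butyldimethylsilyloxy)-3-methylbut-3-en-1-yl]-2-methyloxiran-2-yl}-1-[(2R,3R)-4-methylidene-5-oxo-2-vinyltetrahydrofuran-3-yl]ethyl (2Z)-2-methylbut-2-enoate | C=C[C@H]1OC(=O)C(=C)[C@@H]1[C@@H](OC(=O)/C(C)=C\C)C[C@@]1(C)O[C@@H]1[C@@H](O[Si](C)(C)C(C)(C)C)CC(C)=C | intermediate
25 | (1S)-2-{(2R,3R)-3-[(1S)-1-hydroxy-3-methylbut-3-en-1-yl]-2-methyloxiran-2-yl}-1-[(2R,3R)-4-methylidene-5-oxo-2-vinyltetrahydrofuran-3-yl]ethyl (2Z)-2-methylbut-2-enoate | C=C[C@H]1OC(=O)C(=C)[C@@H]1[C@@H](OC(=O)/C(C)=C\C)C[C@@]1(C)O[C@@H]1[C@@H](O)CC(C)=C | intermediate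
26 | (1R,2S,4Z,6R,7R,8S,10R)-8-angeloyloxy-1,10-epoxy-2-hydroxygermacra-4,11(13)-dien-12,6-olide | C/C1=C/[C@H]2OC(=O)C(=C)[C@@H]2[C@@H](OC(=O)/C(C)=C\C)C[C@@]2(C)O[C@@H]2[C@@H](O)C1 | intermediate
27 | (1R,2S,4R,5S,6S,7R,8S,10R)-8-angeloyloxy-1,10:4,5-diepoxy-2-hydroxygermacr-11(13)-en-12,6-olide | C=C1C(=O)O[C@H]2[C@H]1[C@@H](OC(=O)/C(C)=C\C)C[C@@]1(C)O[C@@H]1[C@@H](O)C[C@@]1(C)O[C@@H]21 | target

**Step count and risks**

Total step count: 16. Longest linear sequence: 15 (steps 1–4 and 6–16; step 5 is a side branch).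

The three steps most likely to fail:

Step 15 (ring-closing metathesis). What may go wrong: oligomerisation by intermolecular metathesis, failure of the hindered 1,1-disubstituted olefin to engage, or closure to the 4E isomer. The fallback moves the ring closure to an earlier stage and a differently substituted chain. It sets out from 20, which carries no angelate and has two bulky silyl ethers that change the folding about C2 and C8. Metathesis of 20 with the same ruthenium catalyst should give the macrocyclic bis-silyl ether F1. Selective removal of the triethylsilyl group with HF·pyridine then gives the macrocyclic C8 alcohol F2, esterification with mixed anhydride 23 gives the silylated macrocyclic angelate F3, and Bu4NF/AcOH returns to the route at 26.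

Step 6 (vinylogous Mukaiyama aldol). What may go wrong: poor facial selectivity at C8, because the promoter may be mismatched with the intrinsic bias of the α-branched β-acyloxy aldehyde, and epimerisation at C7. The fallback sets out from 9 and uses the enantiomeric promoter (from N-tosyl-L-tryptophan), which is then the matched case and should give the 8R adduct F4. This is carried through the operations of steps 7–12: the triethylsilyl ether F5, the methallyl adduct F6, the epoxy alcohol F7, the bis-silyl ether F8, the Mannich base F9, the ammonium iodide F10, the α-methylene lactone F11 and the 8R alcohol F12. The angelate is then introduced with inversion at C8 by Mitsunobu esterification (PPh3, DIAD, 22, PhMe, 0 °C), which returns to the route at 24.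

Step 13 (angelate esterification). What may go wrong: Z-to-E isomerisation of the angeloyl group to the tigloyl isomer, or acyl migration and translactonisation of the free C8 alcohol during the slow, heated acylation. The fallback builds the Z-olefin on the ester instead of transferring it. It sets out from 21, which is esterified at room temperature with 2-[bis(2,2,2-trifluoroethoxy)phosphoryl]propanoic acid (DCC, DMAP, CH2Cl2) to the phosphonopropionate F13. Still–Gennari olefination (KN(SiMe3)2, 18-crown-6, THF, −78 °C; acetaldehyde) then gives the Z-2-methylbut-2-enoate and returns to the route at 24.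

Further compounds
F1 | step 15 | (1R,2S,4Z,6R,7S,8S,10R)-2-(tert-butyldimethylsilyloxy)-1,10-epoxy-8-(triethylsilyloxy)germacra-4,11(13)-dien-12,6-olide | C/C1=C/[C@H]2OC(=O)C(=C)[C@@H]2[C@@H](O[Si](CC)(CC)CC)C[C@@]2(C)O[C@@H]2[C@@H](O[Si](C)(C)C(C)(C)C)C1
F2 | step 15 | (1R,2S,4Z,6R,7R,8S,10R)-2-(tert-butyldimethylsilyloxy)-1,10-epoxy-8-hydroxygermacra-4,11(13)-dien-12,6-olide | C/C1=C/[C@H]2OC(=O)C(=C)[C@@H]2[C@@H](O)C[C@@]2(C)O[C@@H]2[C@@H](O[Si](C)(C)C(C)(C)C)C1
F3 | step 15 | (1R,2S,4Z,6R,7R,8S,10R)-8-angeloyloxy-2-(tert-butyldimethylsilyloxy)-1,10-epoxygermacra-4,11(13)-dien-12,6-olide | C/C1=C/[C@H]2OC(=O)C(=C)[C@@H]2[C@@H](OC(=O)/C(C)=C\C)C[C@@]2(C)O[C@@H]2[C@@H](O[Si](C)(C)C(C)(C)C)C1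
F4 | step 6 | (2E,5R)-5-hydroxy-3-methyl-5-[(2R,3R)-5-oxo-2-vinyltetrahydrofuran-3-yl]pent-2-enal (C8 epimer of 12) | C=C[C@H]1OC(=O)C[C@@H]1[C@H](O)C/C(C)=C/C=O
F5 | step 6 | (2E,5R)-3-methyl-5-[(2R,3S)-5-oxo-2-vinyltetrahydrofuran-3-yl]-5-(triethylsilyloxy)pent-2-enal (C8 epimer of 13) | C=C[C@H]1OC(=O)C[C@@H]1[C@H](O[Si](CC)(CC)CC)C/C(C)=C/C=O
F6 | step 6 | (4S,5R)-4-[(1R,3E,5S)-5-hydroxy-3,7-dimethyl-1-(triethylsilyloxy)octa-3,7-dien-1-yl]-5-vinyldihydrofuran-2(3H)-one (C8 epimer of 15) | C=C[C@H]1OC(=O)C[C@@H]1[C@H](O[Si](CC)(CC)CC)C/C(C)=C/[C@@H](O)CC(C)=C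
F7 | step 6 | C8 epimer of 16 (8R; 1R,2S,10R epoxy alcohol, triethylsilyl ether) | C=C[C@H]1OC(=O)C[C@@H]1[C@H](O[Si](CC)(CC)CC)C[C@@]1(C)O[C@@H]1[C@@H](O)CC(C)=C
F8 | step 6 | C8 epimer of 17 (8R; C2 tert-butyldimethylsilyl ether, C8 triethylsilyl ether) | C=C[C@H]1OC(=O)C[C@@H]1[C@H](O[Si](CC)(CC)CC)C[C@@]1(C)O[C@@H]1[C@@H](O[Si](C)(C)C(C)(C)C)CC(C)=C
F9 | step 6 | C8 epimer of Mannich base 18 (C11 epimers) | C=C[C@H]1OC(=O)C(CN(C)C)[C@@H]1[C@H](O[Si](CC)(CC)CC)C[C@@]1(C)O[C@@H]1[C@@H](O[Si](C)(C)C(C)(C)C)CC(C)=C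
F10 | step 6 | C8 epimer of ammonium iodide 19 (C11 epimers) | C=C[C@H]1OC(=O)C(C[N+](C)(C)C)[C@@H]1[C@H](O[Si](CC)(CC)CC)C[C@@]1(C)O[C@@H]1[C@@H](O[Si](C)(C)C(C)(C)C)CC(C)=C.[I-]
F11 | step 6 | C8 epimer of 20 (8R α-methylene lactone, bis-silyl ether) | C=C[C@H]1OC(=O)C(=C)[C@@H]1[C@H](O[Si](CC)(CC)CC)C[C@@]1(C)O[C@@H]1[C@@H](O[Si](C)(C)C(C)(C)C)CC(C)=C
F12 | step 6 | (4R,5R)-4-[(1R)-2-{(2R,3R)-3-[(1S)-1-(tert-butyldimethylsilyloxy)-3-methylbut-3-en-1-yl]-2-methyloxiran-2-yl}-1-hydroxyethyl]-3-methylidene-5-vinyldihydrofuran-2(3H)-one (C8 epimer of 21) | C=C[C@H]1OC(=O)C(=C)[C@@H]1[C@H](O)C[C@@]1(C)O[C@@H]1[C@@H](O[Si](C)(C)C(C)(C)C)CC(C)=C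
F13 | step 13 | C8 ester of 21 with 2-[bis(2,2,2-trifluoroethoxy)phosphoryl]propanoic acid (epimers at the phosphonate carbon) | C=C[C@H]1OC(=O)C(=C)[C@@H]1[C@@H](OC(=O)C(C)P(=O)(OCC(F)(F)F)OCC(F)(F)F)C[C@@]1(C)O[C@@H]1[C@@H](O[Si](C)(C)C(C)(C)C)CC(C)=C
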